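**Retrosynthetic overview**

1. 17 ⇐ 16: the C8–Cl and C7–OH come from HCl opening (at C8, with inversion) of the all-cis 5,6-dihydroxy-7,8-epoxide.
2. 16 ⇐ 14 (key step): the carbocycle C4a–C5–C6–C7–C8–C8a is closed last, by ring-closing metathesis at C7=C8, and epoxidised in the same operation. Enabling feature: C8 is bonded to C8a and C5 to C4a of the γ-pyrone ring, so at the C7=C8 oxidation level the new ring is a cyclohexa-1,3-diene (C7=C8–C8a=C4a, a "cis-dihydrodiol" of the chromone). It is reachable from a 2-vinyl group and a but-3-enyl chain, and its cis-5,6-diol lies allylic/homoallylic to the new olefin and steers O (then Cl) onto C7/C8.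
3. 14 ⇐ 11: the anti-5,6-diol, the only stereochemical information brought in from outside, comes from a reagent-controlled (E)-γ-borylallylboration of the 3-formyl-2-vinyl-γ-pyrone.
4. 11 ⇐ 7: a 3-hydroxy-γ-pyrone of the kojic acid type; its OH first directs iodination/vinylation of the neighbouring carbon (future C8a) and then, as the triflate, is exchanged for CHO (future C5 on C4a).
5. Ring order: arene and γ-pyrone are bought (4, 1) and joined by Wittig olefination/hydrogenation; the carbocycle is closed in step 11; the transient oxirane formed there is opened in step 12.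

Key step: step 11

Remark: the Ipc2B reagent made from (−)-α-pinene is assumed to add to the Re face of the formyl group of 11, as such reagents normally do with aldehydes; if the sense were reversed, the enantiomeric borane would be used.
Abbreviations: TBS = tert-butyldimethylsilyl; ArTBS = 3-(tert-butyldimethylsilyloxy)-4-methoxyphenyl; Ipc = isopinocampheyl; pin = pinacolato. Locants C4a–C8a are the chromone locants of the target and are also used for the corresponding carbons of the monocyclic precursors.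

**Route**

Step 1
Reactants: 1 5-(benzyloxy)-2-(hydroxymethyl)-4H-pyran-4-one
Product: 2 5-(benzyloxy)-2-(chloromethyl)-4H-pyran-4-one
Conditions: SOCl2, CH2Cl2, 0 °C → rt
Reagents that add atoms: thionyl chloride, O=S(Cl)Cl
Why: Deoxychlorination of an activated primary (pyranyl)methanol through its chlorosulfite, the usual conversion of kojic acid ethers; no stereocentre is involved.

Step 2
Reactants: 2 5-(benzyloxy)-2-(chloromethyl)-4H-pyran-4-one
Product: 3 {[5-(benzyloxy)-4-oxo-4H-pyran-2-yl]methyl}triphenylphosphonium chloride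
Conditions: PPh3, MeCN, reflux
Reagents that add atoms: triphenylphosphine, c1ccc(cc1)P(c1ccccc1)c1ccccc1
Why: SN2 quaternisation of the activated chloride (phosphonium salt formation).

Step 3
Reactants: 3 {[5-(benzyloxy)-4-oxo-4H-pyran-2-yl]methyl}triphenylphosphonium chloride; 4 3-(tert-butyldimethylsilyloxy)-4-methoxybenzaldehyde
Product: 6 (E)-5-(benzyloxy)-2-[2-(ArTBS)ethenyl]-4H-pyran-4-one (E/Z mixture expected; E drawn), via phosphorus ylide 5 (not isolated)
Conditions: LiHMDS, THF, −78 °C → rt
Reagents that add atoms: none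
Why: Wittig olefination of a semi-stabilised ylide with an aryl aldehyde; the olefin geometry is irrelevant because the double bond is hydrogenated in the next step.

Step 4
Reactants: 6 (E)-5-(benzyloxy)-2-[2-(ArTBS)ethenyl]-4H-pyran-4-one
Product: 7 5-hydroxy-2-[2-(ArTBS)ethyl]-4H-pyran-4-one
Conditions: H2 (1 atm), 10% Pd/C, EtOAc, rt
Reagents that add atoms: none
Why: Heterogeneous hydrogenation saturates the styrene-type olefin and hydrogenolyses the enol benzyl ether in one operation, while the γ-pyrone and the aryl silyl ether should survive these mild neutral conditions.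

Step 5
Reactants: 7 5-hydroxy-2-[2-(ArTBS)ethyl]-4H-pyran-4-one
Product: 8 3-hydroxy-2-iodo-6-[2-(ArTBS)ethyl]-4H-pyran-4-one
Conditions: NIS, MeCN, 0 °C
Reagents that add atoms: N-iodosuccinimide, O=C1CCC(=O)N1I
Why: Electrophilic iodination of the 3-hydroxy-γ-pyrone (an enol of phenol-like reactivity) at the free position ortho to OH and next to the ring oxygen (future C8a), the site at which kojic-acid-type pyrones are halogenated.

Step 6
Reactants: 8 3-hydroxy-2-iodo-6-[2-(ArTBS)ethyl]-4H-pyran-4-one
Product: 9 2-ethenyl-3-hydroxy-6-[2-(ArTBS)ethyl]-4H-pyran-4-one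
Conditions: Bu3SnCH=CH2, Pd(PPh3)4 (5 mol%), DMF, 70 °C
Reagents that add atoms: tributyl(vinyl)stannane, C=C[Sn](CCCC)(CCCC)CCCC
Why: Stille coupling at a vinylogous acyl iodide, which undergoes fast oxidative addition and tolerates the free enol OH.

Step 7
Reactants: 9 2-ethenyl-3-hydroxy-6-[2-(ArTBS)ethyl]-4H-pyran-4-one
Product: 10 2-ethenyl-4-oxo-6-[2-(ArTBS)ethyl]-4H-pyran-3-yl trifluoromethanesulfonate
Conditions: Tf2O, pyridine, CH2Cl2, −20 °C
Reagents that add atoms: triflic anhydride, O=S(=O)(OS(=O)(=O)C(F)(F)F)C(F)(F)F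
Why: O-Sulfonylation of the acidic enol turns the hydroxyl that directed step 5 into a cross-coupling handle on the future C4a.

Step 8
Reactants: 10 2-ethenyl-4-oxo-6-[2-(ArTBS)ethyl]-4H-pyran-3-yl trifluoromethanesulfonate
Product: 11 2-ethenyl-4-oxo-6-[2-(ArTBS)ethyl]-4H-pyran-3-carbaldehyde
Conditions: CO (1 atm), Et3SiH, Pd(OAc)2/dppp (cat.), Et3N, DMF, 70 °C
Reagents that add atoms: carbon monoxide, [C-]#[O+]
Why: Palladium-catalysed reductive carbonylation (formylation) of an enol triflate: oxidative addition, CO insertion and hydride transfer from the silane to the acyl-palladium species.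

Step 9
Reactants: 11 2-ethenyl-4-oxo-6-[2-(ArTBS)ethyl]-4H-pyran-3-carbaldehyde
Product: 13 3-[(1S,2R)-1,2-dihydroxybut-3-en-1-yl]-2-ethenyl-6-[2-(ArTBS)ethyl]-4H-pyran-4-one, via boron adduct 12 (not isolated)
Conditions: (+)-Ipc2BH [from (−)-α-pinene], allenyl-Bpin, THF, 0 °C; then 11, −78 °C; then NaBO3·4H2O, THF/H2O, 0 °C
Reagents that add atoms: allenylboronic acid pinacol ester, C=C=CB1OC(C)(C)C(C)(C)O1; sodium perborate, [Na+].[Na+].O[B-]1(O)OO[B-](O)(O)OO1
Why: Brown-type allylboration with the (E)-γ-borylallyl-diisopinocampheylborane made in the flask by allene hydroboration: the closed chair transition state of the E reagent gives the anti C5–O/C6–B relationship, the isopinocampheyl groups direct attack to the Re face of the aldehyde (C5 S), and oxidation replaces C6–B by C6–OH with retention (C6 R).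

Step 10
Reactants: 13 3-[(1S,2R)-1,2-dihydroxybut-3-en-1-yl]-2-ethenyl-6-[2-(ArTBS)ethyl]-4H-pyran-4-one
Product: 14 3-[(1S,2R)-1,2-dihydroxybut-3-en-1-yl]-2-ethenyl-6-[2-(3-hydroxy-4-methoxyphenyl)ethyl]-4H-pyran-4-one
Conditions: TBAF, AcOH, THF, 0 °C
Reagents that add atoms: none
Why: Buffered fluoride cleavage of the aryl silyl ether; any material that already lost the silyl group in step 9 converges on the same product.

Step 11
Reactants: 14 3-[(1S,2R)-1,2-dihydroxybut-3-en-1-yl]-2-ethenyl-6-[2-(3-hydroxy-4-methoxyphenyl)ethyl]-4H-pyran-4-one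
Product: 16 (5S,6S,7S,8S)-7,8-epoxy-5,6-dihydroxy-2-[2-(3-hydroxy-4-methoxyphenyl)ethyl]-5,6,7,8-tetrahydro-4H-chromen-4-one (oxirane cis to both hydroxyls), via cis-dihydrodiol 15 (not isolated)
Conditions: Hoveyda–Grubbs II (5 mol%), CH2Cl2 (5 mM), 40 °C; Florisil plug; then m-CPBA, NaHCO3, CH2Cl2, 0 °C
Reagents that add atoms: m-chloroperbenzoic acid, O=C(OO)c1cccc(Cl)c1
Why: A ruthenium alkylidene formed at the terminal olefin next to C6 undergoes [2+2]/retro-[2+2] exchange with the 2-vinyl group on C8a and expels ethylene, which closes the carbocycle at C7=C8 as the cyclohexa-1,3-diene 15; the peracid then adds oxygen to C7=C8 in one concerted syn step. The closest known reaction types are ring-closing metathesis of ortho-vinylaryl butenediols to 1,2-dihydronaphthalene-1,2-diols and the syn-selective peracid epoxidation of free cis-dihydrodiols of arenes. The carbocycle closes by six-membered ring-closing olefin metathesis and the oxirane by syn addition to the new olefin. C7 and C8 are set by substrate control: the allylic C6–OH and the homoallylic C5–OH, both on the same face, hydrogen-bond the peracid (Henbest-type delivery) so that the oxirane oxygen arrives cis to them, while C5 and C6 are not touched. The step needs ring closure instead of oligomerisation, secured by high dilution and by the strain-free conjugated diene that results, and it needs oxidation of C7=C8 only, secured by the electron-poor vinylogous-ester C2=C3 bond and the directing hydroxyls. The dehydration-prone dihydrodiol 15 is spared by the NaHCO3 buffer and by not isolating it.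

Step 12
Reactants: 16 (5S,6S,7S,8S)-7,8-epoxy-5,6-dihydroxy-2-[2-(3-hydroxy-4-methoxyphenyl)ethyl]-5,6,7,8-tetrahydro-4H-chromen-4-one
Product: 17 (5S,6S,7S,8R)-8-chloro-5,6,7-trihydroxy-2-[2-(3-hydroxy-4-methoxyphenyl)ethyl]-5,6,7,8-tetrahydro-4H-chromen-4-one
Conditions: HCl (1 M in Et2O), THF, −30 → 0 °C
Reagents that add atoms: hydrogen chloride, Cl
Why: Acid-promoted SN2 opening of the oxirane by chloride, the way diol epoxides of dihydroarenes give trans-chlorohydrins: C8 lies next to the pyrone π system whereas C7 is deactivated by the adjacent C6 oxygen, so chlorine should enter C8 with inversion, anti to the oxygen that stays on C7.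

**Compound list**

1 | 5-(benzyloxy)-2-(hydroxymethyl)-4H-pyran-4-one (O-benzylkojic acid) | O=c1cc(CO)occ1OCc1ccccc1 | starting material
2 | 5-(benzyloxy)-2-(chloromethyl)-4H-pyran-4-one | O=c1cc(CCl)occ1OCc1ccccc1 | intermediate
3 | {[5-(benzyloxy)-4-oxo-4H-pyran-2-yl]methyl}triphenylphosphonium chloride | [Cl-].O=c1cc(C[P+](c2ccccc2)(c2ccccc2)c2ccccc2)occ1OCc1ccccc1 | intermediate
4 | 3-(tert-butyldimethylsilyloxy)-4-methoxybenzaldehyde | COc1ccc(C=O)cc1O[Si](C)(C)C(C)(C)C | starting material
5 | phosphorus ylide derived from 3 | O=c1cc(C=P(c2ccccc2)(c2ccccc2)c2ccccc2)occ1OCc1ccccc1 | intermediate (not isolated)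
6 | (E)-5-(benzyloxy)-2-{2-[3-(tert-butyldimethylsilyloxy)-4-methoxyphenyl]ethenyl}-4H-pyran-4-one (E/Z mixture expected, E drawn) | O=c1cc(/C=C/c2ccc(OC)c(O[Si](C)(C)C(C)(C)C)c2)occ1OCc1ccccc1 | intermediate
7 | 5-hydroxy-2-{2-[3-(tert-butyldimethylsilyloxy)-4-methoxyphenyl]ethyl}-4H-pyran-4-one | O=c1cc(CCc2ccc(OC)c(O[Si](C)(C)C(C)(C)C)c2)occ1O | intermediate
8 | 3-hydroxy-2-iodo-6-{2-[3-(tert-butyldimethylsilyloxy)-4-methoxyphenyl]ethyl}-4H-pyran-4-one | O=c1cc(CCc2ccc(OC)c(O[Si](C)(C)C(C)(C)C)c2)oc(I)c1O | intermediate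
9 | 2-ethenyl-3-hydroxy-6-{2-[3-(tert-butyldimethylsilyloxy)-4-methoxyphenyl]ethyl}-4H-pyran-4-one | O=c1cc(CCc2ccc(OC)c(O[Si](C)(C)C(C)(C)C)c2)oc(C=C)c1O | intermediate
10 | 2-ethenyl-4-oxo-6-{2-[3-(tert-butyldimethylsilyloxy)-4-methoxyphenyl]ethyl}-4H-pyran-3-yl trifluoromethanesulfonate | O=c1cc(CCc2ccc(OC)c(O[Si](C)(C)C(C)(C)C)c2)oc(C=C)c1OS(=O)(=O)C(F)(F)F | intermediate
11 | 2-ethenyl-4-oxo-6-{2-[3-(tert-butyldimethylsilyloxy)-4-methoxyphenyl]ethyl}-4H-pyran-3-carbaldehyde | O=Cc1c(C=C)oc(CCc2ccc(OC)c(O[Si](C)(C)C(C)(C)C)c2)cc1=O | intermediate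
12 | boron adduct: the but-3-enyl chain of 13 with O–B(Ipc)2 on the carbinol carbon next to the pyrone and Bpin on the neighbouring carbon, same spatial arrangement as in 13 | C=Cc1oc(CCc2ccc(OC)c(O[Si](C)(C)C(C)(C)C)c2)cc(=O)c1[C@H](OB([C@H]3C[C@H]4C[C@H](C4(C)C)[C@@H]3C)[C@H]3C[C@H]4C[C@H](C4(C)C)[C@@H]3C)[C@H](B3OC(C)(C)C(C)(C)O3)C=C | intermediate (not isolated)
13 | 3-[(1S,2R)-1,2-dihydroxybut-3-en-1-yl]-2-ethenyl-6-{2-[3-(tert-butyldimethylsilyloxy)-4-methoxyphenyl]ethyl}-4H-pyran-4-one (anti-diol) | C=Cc1oc(CCc2ccc(OC)c(O[Si](C)(C)C(C)(C)C)c2)cc(=O)c1[C@H](O)[C@H](O)C=C | intermediate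
14 | 3-[(1S,2R)-1,2-dihydroxybut-3-en-1-yl]-2-ethenyl-6-[2-(3-hydroxy-4-methoxyphenyl)ethyl]-4H-pyran-4-one | C=Cc1oc(CCc2ccc(OC)c(O)c2)cc(=O)c1[C@H](O)[C@H](O)C=C | intermediate
15 | (5S,6R)-5,6-dihydroxy-2-[2-(3-hydroxy-4-methoxyphenyl)ethyl]-5,6-dihydro-4H-chromen-4-one (cis-diol, C7=C8) | COc1ccc(CCc2cc(=O)c3c(o2)C=C[C@@H](O)[C@H]3O)cc1O | intermediate (not isolated)
16 | (5S,6S,7S,8S)-7,8-epoxy-5,6-dihydroxy-2-[2-(3-hydroxy-4-methoxyphenyl)ethyl]-5,6,7,8-tetrahydro-4H-chromen-4-one (oxirane and both hydroxyls on one face) | COc1ccc(CCc2cc(=O)c3c(o2)[C@H]4O[C@H]4[C@@H](O)[C@H]3O)cc1O | intermediate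
17 | (5S,6S,7S,8R)-8-chloro-5,6,7-trihydroxy-2-[2-(3-hydroxy-4-methoxyphenyl)ethyl]-5,6,7,8-tetrahydro-4H-chromen-4-one | COc1ccc(CCc2cc(=O)c3c(o2)[C@H](Cl)[C@@H](O)[C@@H](O)[C@H]3O)cc1O | target

**Step count and risks**

Total step count: 12. Longest linear sequence: 12 steps (from 1; aldehyde 4 enters in step 3).

Steps most likely to fail:

1. Step 11. The conjugated, electron-poor 2-vinyl group may enter the metathesis cycle slowly, so that cross-metathesis oligomers form. The free dihydrodiol may lose water and aromatise before it is oxidised. Oxygen transfer may also lose facial selectivity if hydrogen bonding to the peracid is weak. The fallback sets out from 13 and comes back at 17. The diol of 13 is tied up with 2,2-dimethoxypropane and PPTS as the acetonide F1. Ring-closing metathesis of this substrate, which has no free allylic OH, gives the stable dihydrodiol acetonide F2. NBS in aqueous THF forms the bromonium ion on the face opposite the dioxolane, and water opens it at C8 to give the bromohydrin F3 (8-OH cis to the dioxolane, 7-Br trans). K2CO3 in methanol closes the oxirane with inversion at C7 and removes the aryl silyl ether, giving the syn-epoxide acetonide F4. Hydrochloric acid in THF then opens the oxirane at C8 and hydrolyses the acetonide to 17.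

2. Step 9. The γ-pyrone carbonyl next to the formyl group may disturb the closed transition state and erode facial discrimination. During the oxidative work-up the β-oxygenated allylboronate may eliminate to a 1,3-diene, or the base-sensitive 2-vinylpyrone may be attacked by peroxide. The fallback sets out from 11 and comes back at 14. An iridium-catalysed transfer-hydrogenative anti-selective (benzoyloxy)allylation of 11 with allylidene dibenzoate and 2-propanol, with the bisphosphine enantiomer that gives the (1S,2R) product, delivers the anti-diol monobenzoate F5 without any boron oxidation. K2CO3 in methanol at 0 °C then removes the benzoate and the aryl silyl ether to give 14.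

3. Step 8. Palladium hydride formed from the silane may reduce or hydrosilylate the conjugated vinyl group, or may simply replace the triflate by hydrogen. The fallback sets out from 10 and comes back at 11. Stille coupling of 10 with (tributylstannyl)methanol gives the hydroxymethyl compound F6, which is oxidised with MnO2 to 11, so that neither CO nor a hydride source is needed.

**Further compounds**

F1 | step 11 | acetonide of 13: 2-ethenyl-3-[(4S,5R)-2,2-dimethyl-5-ethenyl-1,3-dioxolan-4-yl]-6-{2-[3-(tert-butyldimethylsilyloxy)-4-methoxyphenyl]ethyl}-4H-pyran-4-one | C=Cc1oc(CCc2ccc(OC)c(O[Si](C)(C)C(C)(C)C)c2)cc(=O)c1[C@@H]3OC(C)(C)O[C@@H]3C=C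
F2 | step 11 | 5,6-O-isopropylidene derivative of the aryl TBS ether of 15 (cis-dihydrodiol acetonide, C7=C8) | COc1ccc(CCc2cc(=O)c3c(o2)C=C[C@H]4OC(C)(C)O[C@@H]34)cc1O[Si](C)(C)C(C)(C)C
F3 | step 11 | bromohydrin: 7-bromo-8-hydroxy-5,6-O-isopropylidene compound, 8-OH cis and 7-Br trans to the dioxolane, aryl TBS ether | COc1ccc(CCc2cc(=O)c3c(o2)[C@@H](O)[C@H](Br)[C@H]4OC(C)(C)O[C@@H]34)cc1O[Si](C)(C)C(C)(C)C
F4 | step 11 | 5,6-O-isopropylidene derivative of 16 (oxirane cis to the dioxolane, free phenol) | COc1ccc(CCc2cc(=O)c3c(o2)[C@H]4O[C@H]4[C@H]5OC(C)(C)O[C@@H]35)cc1O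
F5 | step 9 | (1S,2R)-1-hydroxy-1-(2-ethenyl-4-oxo-6-{2-[3-(tert-butyldimethylsilyloxy)-4-methoxyphenyl]ethyl}-4H-pyran-3-yl)but-3-en-2-yl benzoate | C=Cc1oc(CCc2ccc(OC)c(O[Si](C)(C)C(C)(C)C)c2)cc(=O)c1[C@H](O)[C@H](OC(=O)c2ccccc2)C=C
F6 | step 8 | 2-ethenyl-3-(hydroxymethyl)-6-{2-[3-(tert-butyldimethylsilyloxy)-4-methoxyphenyl]ethyl}-4H-pyran-4-one | C=Cc1oc(CCc2ccc(OC)c(O[Si](C)(C)C(C)(C)C)c2)cc(=O)c1CO
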